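Read the brake on this catalyst from the flasks that straddle the north charge, and let that one number carry the questions.

| flask | substrate | catalyst | time |
|---|---|---|---|
| north | 300 mM | 15.0 mM |  |
| south-west | 150 mM | 15.0 mM |  |
| north-east | 300 mM | 45.0 mM |  |
| north-west | 600 mM | 15.0 mM |  |
| south | 150 mM | 30.0 mM | 8.8 min |

| run | time / min | [target] / mM |
|---|---|---|
| north run | 0.39 | 6.7 |
| north run | 1.2 | 14.9 |
| north run | 2.3 | 27.2 |
| north run | 3.6 | 48.6 |
| north run | 5.1 | 68.8 |
| north run | 6.9 | 91.6 |
| north run | 8.8 | 114.6 |
| south-west run | 0.39 | 2.2 |
| south-west run | 1.2 | 8.2 |
| south-west run | 2.3 | 20.4 |
| south-west run | 3.6 | 31.5 |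
| south-west run | 5.1 | 41.5 |
| south-west run | 6.9 | 51.2 |
| south-west run | 8.8 | 65.0 |
| north-east run | 0.39 | 15.3 |
| north-east run | 1.2 | 44.4 |
| north-east run | 2.3 | 82.9 |
| north-east run | 3.6 | 123.7 |
| north-east run | 5.1 | 164.2 |
| north-east run | 6.9 | 207.7 |
| north-east run | 8.8 | 241.9 |
| north-west run | 0.39 | 8.8 |
| north-west run | 1.2 | 20.3 |
| north-west run | 2.3 | 40.8 |
| north-west run | 3.6 | 67.0 |
| north-west run | 5.1 | 99.4 |
| north-west run | 6.9 | 142.4 |
| north-west run | 8.8 | 191.0 |

(readings scatter by 2 mM)

1. the power of [catalyst] that the first rate follows, about the charge of the north run; measure it at two percent of substrate made into target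
2. the power of [substrate] that the first rate follows, about the charge of the north run; measure it at two percent of substrate made into target (one fixed amount of target, the same in the runs compared)
3. the south-west run starts with 150 mM less of substrate than the north run, and with no target. Compared where both hold the same amount of substrate, once fifteen percent of what the south-west run was charged with has turned into target, is the south-west run faster, slower or alike (within a tenth)?
4. target in the south run at 8.8 min, as a share of the substrate charged

- Overall: substrate -> target, with catalyst as catalyst.
- Constant volume, constant temperature.
- The analysis sees a species whether free or bound.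
- An order is taken over about fifteen percent of the charge, up and down.

At the common time 2.3 min, the north-east run holds 3.05 times the target of the north run for 3.00 times the catalyst, so my reckoning takes the catalyst order as 1.01. The north-west run against the north run gives a substrate order of 0.585, but that span lies wholly above the north charge. The better link is the north-west run against the south-west run, whose ratio at that time reads 2.00 for 4.00 times the substrate.

Let the rate follow c(substrate)/(half-brake + c(substrate)). The half-brake, the substrate level at which the catalyst works at half its ceiling (the half-saturation constant), then reads 300 mM, within the scatter of those readings. About the north charge the order is half-brake/(half-brake + c(substrate)), or 0.500.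

Now turn it into a time. The south-west run makes 8.87 mM min⁻¹, which gives a pseudo-first-order clock of 11.3 min, and the south run, with twice the catalyst, has 5.64 min. Elapsed time over the clock equals the natural logarithm of the substrate's fall plus the substrate used over the half-brake. The south run has 1.56 clocks by 8.8 min, and a share of 70.0% needs 1.55, so I commit to about that share.

The north run's last interval still makes 12.1 mM min⁻¹, level within the scatter with the 11.8 mM min⁻¹ of its first 2.3 min, although substrate is down to 185 mM. Target therefore seems to add rate, and at equal substrate the south-west run holds 150 mM less of it, so I expect that run to be slower.

The forecast gives 0.97 (0.85 to 1.1), 0.6 (0.4 to 0.8), slower, and 66% (59% to 73%), on the ground that “Target therefore helps”. Its substrate order stands above mine and its share below mine.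

    catalyst + substrate → target + catalyst (6.120 M⁻¹ min⁻¹)
    catalyst + substrate ⇌ idle catalyst-substrate complex, settled at all times (3.750 M⁻¹)
    substrate + target → 2 target (0.1392 M⁻¹ min⁻¹)

The south run holds 70.1% of its charge at 8.8 min. About the north charge the first rate follows catalyst with power 0.97 and substrate with power 0.51, and at equal substrate the south-west run is slower, at 0.76 of the north rate. The north-east run, with 3.00 times the catalyst of the south-west run, has a clock of 3.76 min, and with the half-brake of 300 mM the rule puts a quarter of the charge at 2.02 min; that run reached it at 2.08 min.

The runs were generated by integration from invented constants, and the scatter is random.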